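**Plan**

- Ring names: the dimethoxyphenyl ring is ring B (C1'–C6'). The apigenin unit has benzo ring D (C4a''–C8a''), pyranone ring E and 4-hydroxyphenyl ring F. The second flavone has benzo ring A and pyranone ring C.
- Cuts, in order: the five O-benzyl groups; ring C at O1–C2 and C2–C3 (back to a ring B benzoic acid and a bought ring A acetophenone); ring E at O1''–C2'' and C2''–C3'' (back to an acetophenone and a bought ring F aldehyde); the acetyl bond C4''–C4a''; last, ring D at the bond from C8'' to a neighbouring oxygenated carbon.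
- Enabling feature: C8'' of ring D carries C3' of ring B and lies between the oxygen-bearing carbons C7'' and C8a''. It therefore maps onto the benzylic carbon of a ring B arylacetyl group, and ring D onto a 6-aryl-3,5-dioxohexanoate closed by an intramolecular Claisen condensation. The hindered C3'–C8'' biaryl bond is never made by coupling.
- Forward: ring B is bought as methyl vanillate and given a two-carbon arm (allylation, Claisen rearrangement, oxidative cleavage). The arm is extended to the triketide, ring D is closed, then ring E, then ring C onto bought ring A, and the benzyl groups are removed.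
- Stereochemistry: the target has no stereocentre and its biaryl axis is unassigned. The E-alkene of the chalcone disappears when ring E forms.

Key step: step 7

Remarks on the chemistry: the biaryl axis is treated as configurationally undefined, as drawn. 2-Hydroxy-4,6-bis(benzyloxy)acetophenone is taken as a purchasable compound (otherwise one benzylation step from 2,4,6-trihydroxyacetophenone).

**Route**

Step 1
Reactants: 1 methyl vanillate (methyl 4-hydroxy-3-methoxybenzoate); 2 allyl bromide
Product: 3 methyl 4-(allyloxy)-3-methoxybenzoate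
Conditions: K2CO3, acetone, reflux
Reagents that add atoms: none
Why: Williamson ether synthesis, in which the carbonate-generated phenoxide of 1 displaces bromide from the allylic halide by SN2 while the methyl ester is inert to K2CO3 in acetone.

Step 2
Reactants: 3 methyl 4-(allyloxy)-3-methoxybenzoate
Product: 4 methyl 3-allyl-4-hydroxy-5-methoxybenzoate
Conditions: N,N-diethylaniline, 200 °C
Reagents that add atoms: none
Why: Aromatic Claisen rearrangement, in which the [3,3]-sigmatropic shift can only reach the unsubstituted ortho carbon because the other ortho position bears the methoxy group, and tautomerization of the dienone restores the phenol.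

Step 3
Reactants: 4 methyl 3-allyl-4-hydroxy-5-methoxybenzoate
Product: 5 methyl 3-allyl-4,5-dimethoxybenzoate
Conditions: MeI, K2CO3, DMF, rt
Reagents that add atoms: iodomethane, CI
Why: Williamson O-methylation of the hindered but acidic phenol in a dipolar aprotic solvent, under conditions too mild to move the allyl double bond into conjugation.

Step 4
Reactants: 5 methyl 3-allyl-4,5-dimethoxybenzoate
Product: 6 methyl 3,4-dimethoxy-5-(2-oxoethyl)benzoate
Conditions: O3, CH2Cl2/MeOH, −78 °C (Sudan Red 7B end point); then Me2S, −78 °C → rt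
Reagents that add atoms: ozone, [O-][O+]=O
Why: Ozonolysis with reductive work-up, in which the isolated terminal alkene reacts far faster than the ester-deactivated arene, the dye marks the end point, and the arylacetaldehyde is used at once to avoid enolization and air oxidation.

Step 5
Reactants: 6 methyl 3,4-dimethoxy-5-(2-oxoethyl)benzoate
Product: 7 2-[2,3-dimethoxy-5-(methoxycarbonyl)phenyl]acetic acid
Conditions: NaClO2, NaH2PO4, 2-methylbut-2-ene, t-BuOH/H2O, 0 °C → rt
Reagents that add atoms: sodium chlorite, [Na+].[O-]Cl=O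
Why: Pinnick oxidation, in which chlorous acid converts the aldehyde into the acid without touching the benzylic CH2 or the ester, and 2-methylbut-2-ene traps the hypochlorous acid that would otherwise chlorinate the electron-rich ring.

Step 6
Reactants: 7 2-[2,3-dimethoxy-5-(methoxycarbonyl)phenyl]acetic acid; 8 methyl acetoacetate
Product: 10 methyl 6-[2,3-dimethoxy-5-(methoxycarbonyl)phenyl]-3,5-dioxohexanoate, via acyl imidazolide 9 (not isolated)
Conditions: 7, CDI, THF, rt; then added to 8 (3 equiv) + LiN(i-Pr)2 (6 equiv), THF, −78 °C → −20 °C; then 1 M HCl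
Reagents that add atoms: 1,1'-carbonyldiimidazole, O=C(n1ccnc1)n1ccnc1 (its imidazolyl group is carried only in intermediate 9)
Why: Acylation of the acetoacetate dianion by an N-acylimidazole, in which the terminal (gamma) carbanion is the most nucleophilic site, the imidazolide is far more electrophilic than the methyl benzoate at −78 °C, and the excess dianion absorbs the acidic proton of the diketo ester product.

Step 7
Reactants: 10 methyl 6-[2,3-dimethoxy-5-(methoxycarbonyl)phenyl]-3,5-dioxohexanoate
Product: 11 methyl 3,4-dimethoxy-5-(2,4,6-trihydroxyphenyl)benzoate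
Conditions: NaN(SiMe3)2 (3 equiv), THF (0.02 M), argon, −78 °C → 60 °C; then degassed 1 M HCl, 0 °C
Reagents that add atoms: none
Why: Excess NaN(SiMe3)2 converts 10 into its dianions; in the 4,6-dianion the benzylic C6, the last-formed and least stabilized carbanion site, adds to the un-enolized ester carbonyl C1, methoxide is expelled, and the 2-arylcyclohexane-1,3,5-trione tautomerizes to the phloroglucinol, whose phenoxide should make the sequence irreversible. The closest known reaction types are the biomimetic Claisen cyclization of polyketo esters to phloroglucinols and the Dieckmann-type closure of 6-aryl-5-oxohexanoates to 2-arylcyclohexane-1,3-diones, which this substrate combines. Ring D closes in the 6-(enolendo)-exo-trig mode by joining the aryl-bearing carbon (future C8'') to an oxygenated ortho carbon. No stereocentre is formed. The step needs C-acylation at C6 rather than O-acylation to a 6-benzyl-4-hydroxy-2-pyrone, retro-Claisen cleavage or attack on the ring B benzoate; this should be secured by a hindered non-nucleophilic base in excess (the diketone stays enolized and the base does not add to either ester), by the aryl-acidified C6, by high dilution and by aromatization as the driving force. Because the product is mirror-symmetric, it does not matter which chain carbonyl ends up as C7'' or C8a''.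

Step 8
Reactants: 11 methyl 3,4-dimethoxy-5-(2,4,6-trihydroxyphenyl)benzoate
Product: 13 methyl 3-(3-acetyl-2,4,6-trihydroxyphenyl)-4,5-dimethoxybenzoate, via ketiminium chloride 12 (not isolated)
Conditions: MeCN, ZnCl2, HCl (gas), Et2O, 0 °C; then H2O, 90 °C
Reagents that add atoms: acetonitrile, CC#N; water, O; hydrogen chloride, Cl (chloride only in the counter-ion of intermediate 12)
Why: Houben–Hoesch acylation, in which the ZnCl2/HCl-activated nitrile attacks one of the two equivalent, doubly hydroxyl-activated CH positions of the symmetric phloroglucinol, the iminium salt deactivates the ring against a second acylation, and warm water hydrolyses it to the methyl ketone while the much less nucleophilic ring B is left alone.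

Step 9
Reactants: 13 methyl 3-(3-acetyl-2,4,6-trihydroxyphenyl)-4,5-dimethoxybenzoate
Product: 14 methyl 3-[3-acetyl-4,6-bis(benzyloxy)-2-hydroxyphenyl]-4,5-dimethoxybenzoate
Conditions: BnBr (2.05 equiv), K2CO3 (2.2 equiv), acetone, reflux
Reagents that add atoms: benzyl bromide, BrCc1ccccc1
Why: Selective Williamson benzylation as practised on 3-substituted phloroacetophenones, in which the hydroxyl para to the acetyl group (most acidic, not hydrogen-bonded) reacts first, the ortho hydroxyl next to the ring CH second, and the hydroxyl wedged between the acetyl group and the twisted ring B stays chelated and shielded, so two equivalents of benzyl bromide should stop at 14.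

Step 10
Reactants: 14 methyl 3-[3-acetyl-4,6-bis(benzyloxy)-2-hydroxyphenyl]-4,5-dimethoxybenzoate; 15 4-(benzyloxy)benzaldehyde
Product: 17 3-{4,6-bis(benzyloxy)-3-[(E)-3-(4-benzyloxyphenyl)prop-2-enoyl]-2-hydroxyphenyl}-4,5-dimethoxybenzoic acid, via acetophenone carboxylic acid 16 (not isolated)
Conditions: KOH, EtOH/THF/H2O, 50 °C; then 15, rt; then 1 M HCl
Reagents that add atoms: potassium hydroxide, [K+].[OH-]
Why: Ester saponification followed by Claisen–Schmidt condensation, in which the methyl ketone enolate adds to the non-enolizable aldehyde and E1cB loss of hydroxide gives the conjugated E-enone under thermodynamic control, while the phenoxide and carboxylate charges keep the chalcone open in base.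

Step 11
Reactants: 17 3-{4,6-bis(benzyloxy)-3-[(E)-3-(4-benzyloxyphenyl)prop-2-enoyl]-2-hydroxyphenyl}-4,5-dimethoxybenzoic acid
Product: 18 3-[5,7-bis(benzyloxy)-2-(4-benzyloxyphenyl)-4-oxo-4H-chromen-8-yl]-4,5-dimethoxybenzoic acid
Conditions: I2 (10 mol %), DMSO, 120 °C; then aq. Na2S2O3
Reagents that add atoms: none
Why: Iodine-catalysed oxidative cyclization of a 2'-hydroxychalcone in DMSO, in which the only free phenol (the one next to ring B) adds to the enone carbon and iodine/DMSO dehydrogenate the ring to the 4H-chromen-4-one, fixing the 8-linkage of ring B.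

Step 12
Reactants: 18 3-[5,7-bis(benzyloxy)-2-(4-benzyloxyphenyl)-4-oxo-4H-chromen-8-yl]-4,5-dimethoxybenzoic acid; 19 2-hydroxy-4,6-bis(benzyloxy)acetophenone
Product: 20 2-acetyl-3,5-bis(benzyloxy)phenyl 3-[5,7-bis(benzyloxy)-2-(4-benzyloxyphenyl)-4-oxo-4H-chromen-8-yl]-4,5-dimethoxybenzoate
Conditions: EDC·HCl, DMAP, CH2Cl2/DMF, rt
Reagents that add atoms: none
Why: Steglich esterification, in which the carbodiimide-activated acid is passed through the N-acylpyridinium ion of DMAP to the weakly nucleophilic, hydrogen-bonded phenol of 19, the only hydroxyl present.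

Step 13
Reactants: 20 2-acetyl-3,5-bis(benzyloxy)phenyl 3-[5,7-bis(benzyloxy)-2-(4-benzyloxyphenyl)-4-oxo-4H-chromen-8-yl]-4,5-dimethoxybenzoate
Product: 21 1-[2,4-bis(benzyloxy)-6-hydroxyphenyl]-3-{3-[5,7-bis(benzyloxy)-2-(4-benzyloxyphenyl)-4-oxo-4H-chromen-8-yl]-4,5-dimethoxyphenyl}propane-1,3-dione
Conditions: LiN(SiMe3)2 (2.5 equiv), THF, −78 °C → 0 °C; then 1 M HCl
Reagents that add atoms: none
Why: Baker–Venkataraman rearrangement, in which the lithium enolate of the aryl methyl ketone attacks the neighbouring aryl ester carbonyl through a six-membered transition state and the O-to-C acyl shift is driven by formation of the phenoxide and diketonate, while the hindered amide base spares the existing chromenone.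

Step 14
Reactants: 21 1-[2,4-bis(benzyloxy)-6-hydroxyphenyl]-3-{3-[5,7-bis(benzyloxy)-2-(4-benzyloxyphenyl)-4-oxo-4H-chromen-8-yl]-4,5-dimethoxyphenyl}propane-1,3-dione
Product: 22 5,7-bis(benzyloxy)-8-{5-[5,7-bis(benzyloxy)-4-oxo-4H-chromen-2-yl]-2,3-dimethoxyphenyl}-2-(4-benzyloxyphenyl)-4H-chromen-4-one
Conditions: p-TsOH·H2O (20 mol %), toluene, reflux, Dean–Stark
Reagents that add atoms: none
Why: Acid-catalysed cyclodehydration of an o-hydroxyaryl 1,3-diketone, in which the phenol adds to the aroyl carbonyl and loss of water from the hemiketal gives the 4H-chromen-4-one of ring C, the weak sulfonic acid leaving the benzyl ethers intact.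

Step 15
Reactants: 22 5,7-bis(benzyloxy)-8-{5-[5,7-bis(benzyloxy)-4-oxo-4H-chromen-2-yl]-2,3-dimethoxyphenyl}-2-(4-benzyloxyphenyl)-4H-chromen-4-one
Product: 23 5'-methoxybilobetin
Conditions: H2 (1 atm), Pd/C (10 % palladium on carbon), THF/MeOH, rt
Reagents that add atoms: none
Why: Catalytic hydrogenolysis of benzyl aryl ethers, in which the benzylic C–O bonds are cleaved on palladium much faster than the vinylogous-ester C2=C3 bonds of the two chromenones are reduced and the methyl ethers are inert, so stopping after uptake of five equivalents of hydrogen should give the pentaphenol.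

**Compound list**

1 | methyl vanillate (methyl 4-hydroxy-3-methoxybenzoate) | COC(=O)c1ccc(O)c(OC)c1 | starting material
2 | allyl bromide | C=CCBr | starting material
3 | methyl 4-(allyloxy)-3-methoxybenzoate | COC(=O)c1ccc(OCC=C)c(OC)c1 | intermediate
4 | methyl 3-allyl-4-hydroxy-5-methoxybenzoate | COC(=O)c1cc(CC=C)c(O)c(OC)c1 | intermediate
5 | methyl 3-allyl-4,5-dimethoxybenzoate | COC(=O)c1cc(CC=C)c(OC)c(OC)c1 | intermediate
6 | methyl 3,4-dimethoxy-5-(2-oxoethyl)benzoate | COC(=O)c1cc(CC=O)c(OC)c(OC)c1 | intermediate
7 | 2-[2,3-dimethoxy-5-(methoxycarbonyl)phenyl]acetic acid | COC(=O)c1cc(CC(=O)O)c(OC)c(OC)c1 | intermediate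
8 | methyl acetoacetate | COC(=O)CC(C)=O | starting material
9 | methyl 3-[2-(imidazol-1-yl)-2-oxoethyl]-4,5-dimethoxybenzoate (acyl imidazolide, not isolated) | COC(=O)c1cc(CC(=O)n2ccnc2)c(OC)c(OC)c1 | intermediate
10 | methyl 6-[2,3-dimethoxy-5-(methoxycarbonyl)phenyl]-3,5-dioxohexanoate | COC(=O)CC(=O)CC(=O)Cc1cc(C(=O)OC)cc(OC)c1OC | intermediate
11 | methyl 3,4-dimethoxy-5-(2,4,6-trihydroxyphenyl)benzoate | COC(=O)c1cc(-c2c(O)cc(O)cc2O)c(OC)c(OC)c1 | intermediate
12 | ketiminium chloride of 13 (1-aryl-ethaniminium chloride, not isolated) | COC(=O)c1cc(-c2c(O)cc(O)c(C(C)=[NH2+])c2O)c(OC)c(OC)c1.[Cl-] | intermediate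
13 | methyl 3-(3-acetyl-2,4,6-trihydroxyphenyl)-4,5-dimethoxybenzoate | COC(=O)c1cc(-c2c(O)cc(O)c(C(C)=O)c2O)c(OC)c(OC)c1 | intermediate
14 | methyl 3-[3-acetyl-4,6-bis(benzyloxy)-2-hydroxyphenyl]-4,5-dimethoxybenzoate | COC(=O)c1cc(-c2c(O)c(C(C)=O)c(OCc3ccccc3)cc2OCc2ccccc2)c(OC)c(OC)c1 | intermediate
15 | 4-(benzyloxy)benzaldehyde | O=Cc1ccc(OCc2ccccc2)cc1 | starting material
16 | 3-[3-acetyl-4,6-bis(benzyloxy)-2-hydroxyphenyl]-4,5-dimethoxybenzoic acid (potassium salt in the flask, not isolated) | OC(=O)c1cc(-c2c(O)c(C(C)=O)c(OCc3ccccc3)cc2OCc2ccccc2)c(OC)c(OC)c1 | intermediate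
17 | 3-{4,6-bis(benzyloxy)-3-[(E)-3-(4-benzyloxyphenyl)prop-2-enoyl]-2-hydroxyphenyl}-4,5-dimethoxybenzoic acid | OC(=O)c1cc(-c2c(O)c(C(=O)/C=C/c3ccc(OCc4ccccc4)cc3)c(OCc3ccccc3)cc2OCc2ccccc2)c(OC)c(OC)c1 | intermediate
18 | 3-[5,7-bis(benzyloxy)-2-(4-benzyloxyphenyl)-4-oxo-4H-chromen-8-yl]-4,5-dimethoxybenzoic acid | OC(=O)c1cc(-c2c(OCc3ccccc3)cc(OCc3ccccc3)c3c(=O)cc(-c4ccc(OCc5ccccc5)cc4)oc23)c(OC)c(OC)c1 | intermediate
19 | 2-hydroxy-4,6-bis(benzyloxy)acetophenone | CC(=O)c1c(O)cc(OCc2ccccc2)cc1OCc1ccccc1 | starting material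
20 | 2-acetyl-3,5-bis(benzyloxy)phenyl 3-[5,7-bis(benzyloxy)-2-(4-benzyloxyphenyl)-4-oxo-4H-chromen-8-yl]-4,5-dimethoxybenzoate | CC(=O)c1c(OC(=O)c2cc(-c3c(OCc4ccccc4)cc(OCc4ccccc4)c4c(=O)cc(-c5ccc(OCc6ccccc6)cc5)oc34)c(OC)c(OC)c2)cc(OCc2ccccc2)cc1OCc1ccccc1 | intermediate
21 | 1-[2,4-bis(benzyloxy)-6-hydroxyphenyl]-3-{3-[5,7-bis(benzyloxy)-2-(4-benzyloxyphenyl)-4-oxo-4H-chromen-8-yl]-4,5-dimethoxyphenyl}propane-1,3-dione | O=C(CC(=O)c1cc(-c2c(OCc3ccccc3)cc(OCc3ccccc3)c3c(=O)cc(-c4ccc(OCc5ccccc5)cc4)oc23)c(OC)c(OC)c1)c1c(O)cc(OCc2ccccc2)cc1OCc1ccccc1 | intermediate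
22 | 5,7-bis(benzyloxy)-8-{5-[5,7-bis(benzyloxy)-4-oxo-4H-chromen-2-yl]-2,3-dimethoxyphenyl}-2-(4-benzyloxyphenyl)-4H-chromen-4-one | COc1cc(-c2cc(=O)c3c(OCc4ccccc4)cc(OCc4ccccc4)cc3o2)cc(-c2c(OCc3ccccc3)cc(OCc3ccccc3)c3c(=O)cc(-c4ccc(OCc5ccccc5)cc4)oc23)c1OC | intermediate
23 | 5'-methoxybilobetin, 8-[5-(5,7-dihydroxy-4-oxo-4H-chromen-2-yl)-2,3-dimethoxyphenyl]-5,7-dihydroxy-2-(4-hydroxyphenyl)-4H-chromen-4-one | COc1cc(-c2cc(=O)c3c(O)cc(O)cc3o2)cc(-c2c(O)cc(O)c3c(=O)cc(-c4ccc(O)cc4)oc23)c1OC | target

**Count and risks**

Total step count: 15. Longest linear sequence: 15 steps (from 1 to 23; all other partners are bought).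

Steps most likely to fail:

1. Step 7. The chain may close through the enolate oxygen (lactonization) instead of the benzylic carbon, the ester may stay locked as its unreactive enolate so that nothing closes, or base-induced chain cleavage and intermolecular condensation may take over. The fallback gives up the ring construction and makes the biaryl bond by cross-coupling. It sets out from 1 and returns at 11.
   - 1 would be brominated ortho to the phenol (Br2, AcOH) to methyl 3-bromo-4-hydroxy-5-methoxybenzoate F1.
   - F1 would be O-methylated (MeI, K2CO3, DMF) to methyl 3-bromo-4,5-dimethoxybenzoate F2.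
   - F2 would be borylated (bis(pinacolato)diboron, PdCl2(dppf), KOAc, dioxane, 90 °C) to methyl 3,4-dimethoxy-5-(4,4,5,5-tetramethyl-1,3,2-dioxaborolan-2-yl)benzoate F3.
   - Commercial 1,3,5-tris(benzyloxy)benzene would be iodinated (N-iodosuccinimide, MeCN) to 1,3,5-tris(benzyloxy)-2-iodobenzene F4.
   - Suzuki–Miyaura coupling of F3 with F4 (Pd(OAc)2, SPhos, K3PO4, toluene/H2O, 100 °C) should give methyl 3,4-dimethoxy-5-[2,4,6-tris(benzyloxy)phenyl]benzoate F5.
   - Hydrogenolysis of F5 (H2, Pd/C, THF/MeOH) would deliver 11.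

2. Step 9. Benzylation may take place at the wrong ortho hydroxyl (which would later transpose ring B to the 6-position), run on to the tribenzyl ether, or occur at the remaining ring carbon. The constitution of 14 would be checked by NOE, where the single ring D proton should show contacts to both OCH2 groups. The fallback replaces selective protection by exhaustive protection and selective deprotection. It sets out from 13 and returns at 14.
   - 13 would be fully benzylated (excess BnBr, Cs2CO3, DMF, 60 °C) to methyl 3-[3-acetyl-2,4,6-tris(benzyloxy)phenyl]-4,5-dimethoxybenzoate F6.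
   - One equivalent of BCl3 (CH2Cl2, −78 °C) would then cleave a benzyl ether ortho to the carbonyl by chelation. The ether flanked by both the acetyl group and ring B is twisted out of conjugation and the most Lewis basic, so it should be the one removed, giving 14.

3. Step 6. Proton transfer from the acidic arylacetyl imidazolide or from the product to the dianion may stall the acylation (enolization instead of C–C bond formation), and the dianion may add to the benzoate on warming. The fallback is a neutral acylation of a bis-silyl dienol ether. It sets out from 7 and 8 and returns at 10.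
   - 7 would be converted ((COCl)2, cat. DMF, CH2Cl2) into methyl 3-(2-chloro-2-oxoethyl)-4,5-dimethoxybenzoate F7.
   - 8 would be silylated (Me3SiCl, Et3N) to methyl 3-(trimethylsilyloxy)but-2-enoate F8.
   - F8 would be silylated again (LiN(i-Pr)2, Me3SiCl, THF, −78 °C) to 1-methoxy-1,3-bis(trimethylsilyloxy)buta-1,3-diene F9.
   - Reaction of F7 with F9 (CH2Cl2, −78 °C → 20 °C) and aqueous HCl work-up should give 10 by attack of the diene terminus on the acid chloride without any strong base.

**Further compounds**

F1 | step 7 | methyl 3-bromo-4-hydroxy-5-methoxybenzoate | COC(=O)c1cc(Br)c(O)c(OC)c1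
F2 | step 7 | methyl 3-bromo-4,5-dimethoxybenzoate | COC(=O)c1cc(Br)c(OC)c(OC)c1
F3 | step 7 | methyl 3,4-dimethoxy-5-(4,4,5,5-tetramethyl-1,3,2-dioxaborolan-2-yl)benzoate | COC(=O)c1cc(B2OC(C)(C)C(C)(C)O2)c(OC)c(OC)c1
F4 | step 7 | 1,3,5-tris(benzyloxy)-2-iodobenzene | Ic1c(OCc2ccccc2)cc(OCc2ccccc2)cc1OCc1ccccc1
F5 | step 7 | methyl 3,4-dimethoxy-5-[2,4,6-tris(benzyloxy)phenyl]benzoate | COC(=O)c1cc(-c2c(OCc3ccccc3)cc(OCc3ccccc3)cc2OCc2ccccc2)c(OC)c(OC)c1
F6 | step 9 | methyl 3-[3-acetyl-2,4,6-tris(benzyloxy)phenyl]-4,5-dimethoxybenzoate | COC(=O)c1cc(-c2c(OCc3ccccc3)cc(OCc3ccccc3)c(C(C)=O)c2OCc2ccccc2)c(OC)c(OC)c1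
F7 | step 6 | methyl 3-(2-chloro-2-oxoethyl)-4,5-dimethoxybenzoate | COC(=O)c1cc(CC(Cl)=O)c(OC)c(OC)c1
F8 | step 6 | methyl 3-(trimethylsilyloxy)but-2-enoate (E/Z mixture) | COC(=O)C=C(C)O[Si](C)(C)C
F9 | step 6 | 1-methoxy-1,3-bis(trimethylsilyloxy)buta-1,3-diene | C=C(O[Si](C)(C)C)C=C(OC)O[Si](C)(C)C
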